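(All runs are calculated from invented constants; scatter was added.)

The free catalyst is the actor to watch here: it turns starting material into target, and the levelling-off in your readings suggests it also dies while working.

common to all: free catalyst 0.00300 M

|  | starting material | target | time |
|---|---|---|---|
| dusk | 0.600 M |  |  |
| midnight | 0.300 M |  |  |
| noon | 0.600 M | 0.300 M |  |
| winter | 1.80 M |  |  |
| autumn | 0.600 M |  | 150 min |

- dusk run (time / min: [starting material] / M): 7.5: 0.506; 15: 0.462; 22: 0.442; 30: 0.426; 38: 0.418; 45: 0.417; 52: 0.413; 60: 0.416
- midnight run (time / min: [starting material] / M): 7.5: 0.246; 15: 0.230; 22: 0.219; 30: 0.211; 38: 0.206; 45: 0.208; 52: 0.205; 60: 0.207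
- noon run (time / min: [starting material] / M): 7.5: 0.542; 15: 0.501; 22: 0.476; 30: 0.465; 38: 0.445; 45: 0.432; 52: 0.432; 60: 0.424
- winter run (time / min: [starting material] / M): 7.5: 1.558; 15: 1.453; 22: 1.399; 30: 1.351; 38: 1.316; 45: 1.294; 52: 1.282; 60: 1.263

(readings scatter by 0.003 M)

- Overall: starting material -> target, with free catalyst as catalyst.
- Constant volume, constant temperature.
- A reading of a species includes what of it is bound.
- An order is taken over about fifteen percent of the charge, up and down.

* the exponent of [starting material] in the starting rate at the charge of the dusk run (at the point where two percent of the starting material have become target) (one fixed amount of target, the same in the runs compared)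
* starting material in the autumn run at 150 min, as a share of the starting material charged

Suppose, as my own guess, that the loss of starting material is first order in both [starting material] and [free catalyst], and that the catalyst's death is first order in [free catalyst]. Divide one rate by the other, and time drops out, along with [free catalyst]:

d ln[starting material] / d(catalyst lost) = constant

So a charge of catalyst should carry the logarithm of [starting material] a set distance, whatever the charge of starting material.

A first estimate is the last reading. The dusk run gives 0.366 and the midnight run 0.371, about equal at twice the charge. That also argues for an order of about one in [starting material].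

But the winter run is still falling: it loses 0.0310 M from 45 min to 60 min, more than the scatter of 0.003 M. So 60 min is not the end. I extend its logarithm by its successive steps:

0.287 → 0.330 → 0.354

step ratio = 0.563

tail = 0.0312

0.354 + 0.0312 = 0.385

This is the reach, the logarithm of the charge over the final [starting material]. It leaves a share of 68.0%. By 150 min the tail still open is 9.88 × 10⁻⁴, less than the scatter on the logarithm, so the autumn run should stand at its end.

One objection remains: this tail comes from the winter run, while the dusk readings look flat at 69.3% of the charge. I hold 68.0% with that doubt.

The forecast gives 0.87 and 68.8%, a share higher than mine: “Autumn repeats dusk, so by 150 min it should sit at about 0.413 M, or about 69%.”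

The autumn run holds 67.4% of its charge at 150 min, and the exponent is 1.1.

    free catalyst + starting material → target + free catalyst (11.82 M⁻¹ min⁻¹)
    free catalyst + target ⇌ catalyst-product complex, settled at all times (3.560 M⁻¹)
    free catalyst → spent catalyst (0.09000 min⁻¹)

Parking free catalyst as catalyst-product complex makes no difference to that share. The autumn share puts the reach at 0.394, in place of my 0.385 from the winter run. A quarter of the charge made means a logarithm of 0.288, which is 73.1% of that reach. The dusk run gets there at 19.4 min, and the noon run, charged with target, at 34.9 min.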